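The target is disconnected at two alkenes, C1=C2 in ring B and C13=C14 in the side chain, and both are traced back to one C2=C13 double bond: tying C2 to C13 turns the vicinal C4/C11 stereo-pair into a trans-4-aryl-5-methylcyclohexene, available by auxiliary-controlled Diels–Alder reaction and decarboxylative arylation. A single ruthenium-catalysed ring-rearrangement/cross-metathesis then opens that cyclohexene, closes ring B onto an ortho isopropenyl group (C1) and joins C13 to a chiral terminal alkene carrying C15. The feature exploited is that C2, unlike C13, can reach the isopropenyl carbon through a six-membered ring containing C3, C4, C4a and C8a. Hydrogenation (C1), carboxylation at C6 and deprotection finish.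

Key step: step 11

Remarks on the chemistry
- Atom numbers follow the serrulatane skeleton: C1 is the methyl-bearing ring-B carbon next to C8a, C4 the ring-B carbon carrying the side chain, C5–C8 the arene carbons (CO2H on C6, OH on C7 and C8), C11–C16 the side chain from the C11 methine to the CH2OH carbon. The target is 1R,4S,11S,15R, with the C1 methyl trans to the C4 side chain.
- Assumption: the sense of induction of the iridium–PHOX catalyst in step 12 is assigned from the usual quadrant model for trisubstituted aryl alkenes; should a first run show the opposite sense, the enantiomeric ligand is used and nothing else changes.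

Step 1
Reactants: 1 methyl (S)-3-hydroxy-2-methylpropanoate
Product: 2 methyl (S)-3-[(tert-butyldimethylsilyl)oxy]-2-methylpropanoate
Conditions: TBSCl, imidazole, DMF, 0 °C → rt
Reagents that add atoms: tert-butyldimethylsilyl chloride, CC(C)(C)[Si](C)(C)Cl
Why: Imidazole-promoted silyl ether formation at the primary alcohol leaves the α-stereocentre untouched.

Step 2
Reactants: 2 methyl (S)-3-[(tert-butyldimethylsilyl)oxy]-2-methylpropanoate
Product: 3 (S)-3-[(tert-butyldimethylsilyl)oxy]-2-methylpropanal
Conditions: i-Bu2AlH, CH2Cl2, −78 °C; aq. potassium sodium tartrate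
Reagents that add atoms: none
Why: Partial hydride reduction of the ester stops at the tetrahedral aluminium hemiacetal at −78 °C and releases the aldehyde only on work-up, so the α-centre (future C15) is not epimerised if the aldehyde is used at once.

Step 3
Reactants: 3 (S)-3-[(tert-butyldimethylsilyl)oxy]-2-methylpropanal
Product: 4 (R)-tert-butyldimethyl[(2-methylbut-3-en-1-yl)oxy]silane
Conditions: Ph3PCH3Br, KN(SiMe3)2, THF, 0 °C; then 3, −78 °C → rt
Reagents that add atoms: methyltriphenylphosphonium bromide, C[P+](c1ccccc1)(c1ccccc1)c1ccccc1.[Br-]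
Why: Wittig methylenation with the non-stabilised ylide at low temperature is faster than enolisation of the α-branched aldehyde, and the descriptor changes from S to R only because the priorities change.

Step 4
Reactants: 5 (S)-4-benzyl-2-oxazolidinone
Product: 6 (S)-4-benzyl-3-[(E)-but-2-enoyl]oxazolidin-2-one
Conditions: (E)-crotonic anhydride, LiCl, Et3N, THF, −20 °C → rt
Reagents that add atoms: (E)-crotonic anhydride, C/C=C/C(=O)OC(=O)/C=C/C
Why: Lithium-chloride-assisted N-acylation of the oxazolidinone with the anhydride gives the crotonyl imide without strong base, so the E-alkene and the benzylic stereocentre are untouched.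

Step 5
Reactants: 6 (S)-4-benzyl-3-[(E)-but-2-enoyl]oxazolidin-2-one; 7 buta-1,3-diene
Product: 8 (4S)-4-benzyl-3-[(1S,6S)-6-methylcyclohex-3-ene-1-carbonyl]-1,3-oxazolidin-2-one
Conditions: Et2AlCl (1.4 equiv), 7 (excess), CH2Cl2, −20 → 0 °C
Reagents that add atoms: none
Why: Lewis-acid-promoted auxiliary-controlled Diels–Alder reaction in which Et2AlCl chelates both imide carbonyls and fixes the s-cis enoyl unit, the benzyl group shields one face, and butadiene adds suprafacially to the other, so the E geometry becomes the trans (1S,6S) pair and the methyl-bearing carbon is the future C11.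

Step 6
Reactants: 8 (4S)-4-benzyl-3-[(1S,6S)-6-methylcyclohex-3-ene-1-carbonyl]-1,3-oxazolidin-2-one
Product: 10 (1S,6S)-6-methylcyclohex-3-ene-1-carboxylic acid, via peroxy acid 9 (not isolated)
Conditions: LiOH, H2O2, THF/H2O, 0 °C; Na2SO3; aq. HCl
Reagents that add atoms: hydrogen peroxide (acting as lithium hydroperoxide, it supplies the carboxyl OH oxygen), OO
Why: Hydroperoxide-mediated auxiliary cleavage attacks the exocyclic imide carbonyl selectively, sulfite reduces the peroxy acid, and the peroxide anion does not epoxidise the isolated ring alkene.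

Step 7
Reactants: 10 (1S,6S)-6-methylcyclohex-3-ene-1-carboxylic acid
Product: 11 1,3-dioxoisoindolin-2-yl (1S,6S)-6-methylcyclohex-3-ene-1-carboxylate
Conditions: N-hydroxyphthalimide, N,N'-diisopropylcarbodiimide, DMAP (cat.), CH2Cl2, rt
Reagents that add atoms: N-hydroxyphthalimide, O=C1N(O)C(=O)c2ccccc12
Why: Carbodiimide esterification gives the redox-active ester required for single-electron decarboxylation.

Step 8
Reactants: 12 4-bromo-1,2-dimethoxybenzene
Product: 14 2-(6-bromo-2,3-dimethoxyphenyl)propan-2-ol, via aryllithium 13 (not isolated)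
Conditions: LiN(i-Pr)2, THF, −78 °C; acetone, −78 °C → rt; aq. NH4Cl
Reagents that add atoms: acetone, CC(C)=O
Why: Directed ortho-lithiation removes the proton flanked by OMe and Br, the most acidic one, without bromine–lithium exchange or aryne formation at −78 °C, and the aryllithium then undergoes 1,2-addition to acetone.

Step 9
Reactants: 14 2-(6-bromo-2,3-dimethoxyphenyl)propan-2-ol
Product: 15 1-bromo-3,4-dimethoxy-2-(prop-1-en-2-yl)benzene
Conditions: p-TsOH·H2O (cat.), toluene, 80 °C
Reagents that add atoms: none
Why: Acid-catalysed E1 dehydration of the tertiary benzylic alcohol can give only the isopropenyl group because both β-carbons are methyl groups.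

Step 10
Reactants: 11 1,3-dioxoisoindolin-2-yl (1S,6S)-6-methylcyclohex-3-ene-1-carboxylate; 15 1-bromo-3,4-dimethoxy-2-(prop-1-en-2-yl)benzene
Product: 18 (4S,5S)-4-[3,4-dimethoxy-2-(prop-1-en-2-yl)phenyl]-5-methylcyclohex-1-ene, via aryllithium 16 (not isolated), via arylzinc chloride 17 (not isolated)
Conditions: 15 (2 equiv), n-BuLi, THF, −78 °C; ZnCl2, −78 °C → rt; then 11, NiCl2·glyme (20 mol %), 4,4'-di-tert-butyl-2,2'-bipyridine (40 mol %), THF/DMF, rt; aq. HCl
Reagents that add atoms: none
Why: Nickel-catalysed decarboxylative Negishi-type arylation of a redox-active ester, in which bromine–lithium exchange and transmetallation give the arylzinc, single-electron reduction of the ester releases CO2 and a secondary cyclohex-3-enyl radical, and the aryl–nickel species captures that radical anti to the neighbouring methyl group, setting C4 trans to the untouched C11 centre.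

Step 11
Reactants: 18 (4S,5S)-4-[3,4-dimethoxy-2-(prop-1-en-2-yl)phenyl]-5-methylcyclohex-1-ene; 4 (R)-tert-butyldimethyl[(2-methylbut-3-en-1-yl)oxy]silane
Product: 20 tert-butyl{[(2R,3E,6S)-6-[(1S)-5,6-dimethoxy-4-methyl-1,2-dihydronaphthalen-1-yl]-2-methylhept-3-en-1-yl]oxy}dimethylsilane, via ring-rearranged terminal alkene 19 (not isolated)
Conditions: second-generation Grubbs catalyst RuCl2(H2IMes)(PCy3)(=CHPh) (10 mol %, two portions), 4 (3 equiv), toluene, 80 °C, argon sweep
Reagents that add atoms: none
Why: Proposed new method: a ruthenium alkylidene (the methylidene, or the alkylidene derived from 4) undergoes [2+2] cycloaddition/cycloreversion across C2=C13 and opens the cyclohexene; when the metal is left on C2 it engages the ortho isopropenyl group, forming the arene-conjugated trisubstituted C1=C2 bond and releasing the C13 terminus as a chain alkene (19), which cross-metathesis with 4 turns into C13=C14 with loss of ethylene. The closest known reaction type is ring-rearrangement metathesis of cyclopentenes and strained bicyclic alkenes run in tandem with cross-metathesis, together with ring-closing metathesis of ortho-isopropenyl aryl alkenes to 1-methyl-3,4-dihydronaphthalenes; the untested element is that the ring to be opened is an unstrained cyclohexene. Ring B closes by a six-membered ring-closing metathesis in which C1 and C2 become the endocyclic alkene and the isopropenyl CH2 leaves on ruthenium. No stereocentre is formed: C4, C11 and C15 are sp3 carbons that never carry ruthenium, so the trans C4/C11 relationship of 18 passes unchanged into the open chain, and the C13=C14 geometry is irrelevant because that bond is hydrogenated next. The selectivity needed is chemoselectivity only: re-closure of the opened intermediate to the cyclohexene is fast but degenerate and reversible, closure from C13 would require a seven-membered ring, and closure from C2 gives a hindered conjugated trisubstituted alkene that ruthenium should not reopen, so the equilibrating mixture drains through that exit. Heat, excess 4 and removal of ethylene should make the cross-metathesis that follows irreversible.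

Step 12
Reactants: 20 tert-butyl{[(2R,3E,6S)-6-[(1S)-5,6-dimethoxy-4-methyl-1,2-dihydronaphthalen-1-yl]-2-methylhept-3-en-1-yl]oxy}dimethylsilane
Product: 21 tert-butyl{[(2R,6S)-6-[(1S,4R)-5,6-dimethoxy-4-methyl-1,2,3,4-tetrahydronaphthalen-1-yl]-2-methylheptyl]oxy}dimethylsilane
Conditions: [Ir(cod)(L)]B[3,5-(CF3)2C6H3]4 (2 mol %; L = (R)-4-tert-butyl-2-[2-(di-o-tolylphosphanyl)phenyl]-4,5-dihydrooxazole), H2 (50 bar), CH2Cl2, rt
Reagents that add atoms: none
Why: Iridium–P,N-catalysed asymmetric hydrogenation of an unfunctionalised trisubstituted aryl alkene, in which the chiral cation delivers H2 to the C1=C2 face syn to the C4 side chain (catalyst control over the weak 1,4 substrate bias) so that the C1 methyl ends trans to it (1R in serrulatane numbering), while the disubstituted C13=C14 bond is saturated without creating a stereocentre.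

Step 13
Reactants: 21 tert-butyl{[(2R,6S)-6-[(1S,4R)-5,6-dimethoxy-4-methyl-1,2,3,4-tetrahydronaphthalen-1-yl]-2-methylheptyl]oxy}dimethylsilane
Product: 23 (5R,8S)-8-{(2S,6R)-7-[(tert-butyldimethylsilyl)oxy]-6-methylheptan-2-yl}-3,4-dimethoxy-5-methyl-5,6,7,8-tetrahydronaphthalene-2-carboxylic acid, via aryllithium 22 (not isolated)
Conditions: n-BuLi, TMEDA, Et2O, 0 °C → rt; CO2, −78 °C → rt; aq. HCl (pH 3)
Reagents that add atoms: carbon dioxide, O=C=O
Why: Directed ortho-metalation followed by carboxylation of the aryllithium works because C6–H is the only aryl proton next to a methoxy group, while the silyl ether and the tertiary benzylic C–H bonds at C1 and C4 are inert to the base.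

Step 14
Reactants: 23 (5R,8S)-8-{(2S,6R)-7-[(tert-butyldimethylsilyl)oxy]-6-methylheptan-2-yl}-3,4-dimethoxy-5-methyl-5,6,7,8-tetrahydronaphthalene-2-carboxylic acid
Product: 24 (5R,8S)-3,4-dihydroxy-8-[(2S,6R)-7-hydroxy-6-methylheptan-2-yl]-5-methyl-5,6,7,8-tetrahydronaphthalene-2-carboxylic acid
Conditions: BBr3 (5 equiv), CH2Cl2, −78 → 0 °C; H2O
Reagents that add atoms: none
Why: Lewis-acid ether cleavage with BBr3 demethylates both aryl methyl ethers (the one ortho to the acid with chelation assistance) and cleaves the Si–O bond, and at or below 0 °C the primary alkoxyborane should survive until water releases the alcohol, all four stereocentres being remote from the reacting sites.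

Compound list
1 | methyl (S)-3-hydroxy-2-methylpropanoate | C[C@@H](CO)C(=O)OC | starting material
2 | methyl (S)-3-[(tert-butyldimethylsilyl)oxy]-2-methylpropanoate | C[C@@H](CO[Si](C)(C)C(C)(C)C)C(=O)OC | intermediate
3 | (S)-3-[(tert-butyldimethylsilyl)oxy]-2-methylpropanal | C[C@@H](CO[Si](C)(C)C(C)(C)C)C=O | intermediate
4 | (R)-tert-butyldimethyl[(2-methylbut-3-en-1-yl)oxy]silane | C[C@@H](CO[Si](C)(C)C(C)(C)C)C=C | intermediate
5 | (S)-4-benzyl-2-oxazolidinone | O=C1N[C@@H](Cc2ccccc2)CO1 | starting material
6 | (S)-4-benzyl-3-[(E)-but-2-enoyl]oxazolidin-2-one | C/C=C/C(=O)N1[C@@H](Cc2ccccc2)COC1=O | intermediate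
7 | buta-1,3-diene | C=CC=C | starting material
8 | (4S)-4-benzyl-3-[(1S,6S)-6-methylcyclohex-3-ene-1-carbonyl]-1,3-oxazolidin-2-one | C[C@H]1CC=CC[C@@H]1C(=O)N1[C@@H](Cc2ccccc2)COC1=O | intermediate
9 | (1S,6S)-6-methylcyclohex-3-ene-1-carboperoxoic acid (lithium salt in the flask) | C[C@H]1CC=CC[C@@H]1C(=O)OO | intermediate (not isolated)
10 | (1S,6S)-6-methylcyclohex-3-ene-1-carboxylic acid | C[C@H]1CC=CC[C@@H]1C(=O)O | intermediate
11 | 1,3-dioxoisoindolin-2-yl (1S,6S)-6-methylcyclohex-3-ene-1-carboxylate | C[C@H]1CC=CC[C@@H]1C(=O)ON1C(=O)c2ccccc2C1=O | intermediate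
12 | 4-bromo-1,2-dimethoxybenzene | COc1ccc(Br)cc1OC | starting material
13 | (6-bromo-2,3-dimethoxyphenyl)lithium | COc1ccc(Br)c([Li])c1OC | intermediate (not isolated)
14 | 2-(6-bromo-2,3-dimethoxyphenyl)propan-2-ol | COc1ccc(Br)c(C(C)(C)O)c1OC | intermediate
15 | 1-bromo-3,4-dimethoxy-2-(prop-1-en-2-yl)benzene | COc1ccc(Br)c(C(C)=C)c1OC | intermediate
16 | [3,4-dimethoxy-2-(prop-1-en-2-yl)phenyl]lithium | COc1ccc([Li])c(C(C)=C)c1OC | intermediate (not isolated)
17 | chlorido[3,4-dimethoxy-2-(prop-1-en-2-yl)phenyl]zinc | COc1ccc([Zn]Cl)c(C(C)=C)c1OC | intermediate (not isolated)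
18 | (4S,5S)-4-[3,4-dimethoxy-2-(prop-1-en-2-yl)phenyl]-5-methylcyclohex-1-ene | C1[C@H](C)[C@@H](c2ccc(OC)c(OC)c2C(C)=C)CC=C1 | intermediate (key-step precursor)
19 | (1S)-5,6-dimethoxy-4-methyl-1-[(2S)-pent-4-en-2-yl]-1,2-dihydronaphthalene | C=CC[C@H](C)[C@@H]1CC=C(C)c2c1ccc(OC)c2OC | intermediate (not isolated)
20 | tert-butyl{[(2R,3E,6S)-6-[(1S)-5,6-dimethoxy-4-methyl-1,2-dihydronaphthalen-1-yl]-2-methylhept-3-en-1-yl]oxy}dimethylsilane | C[C@@H](CO[Si](C)(C)C(C)(C)C)/C=C/C[C@H](C)[C@@H]1CC=C(C)c2c1ccc(OC)c2OC | intermediate (key-step product)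
21 | tert-butyl{[(2R,6S)-6-[(1S,4R)-5,6-dimethoxy-4-methyl-1,2,3,4-tetrahydronaphthalen-1-yl]-2-methylheptyl]oxy}dimethylsilane | C[C@@H](CO[Si](C)(C)C(C)(C)C)CCC[C@H](C)[C@@H]1CC[C@@H](C)c2c1ccc(OC)c2OC | intermediate
22 | [(5R,8S)-8-{(2S,6R)-7-[(tert-butyldimethylsilyl)oxy]-6-methylheptan-2-yl}-3,4-dimethoxy-5-methyl-5,6,7,8-tetrahydronaphthalen-2-yl]lithium | C[C@@H](CO[Si](C)(C)C(C)(C)C)CCC[C@H](C)[C@@H]1CC[C@@H](C)c2c1cc([Li])c(OC)c2OC | intermediate (not isolated)
23 | (5R,8S)-8-{(2S,6R)-7-[(tert-butyldimethylsilyl)oxy]-6-methylheptan-2-yl}-3,4-dimethoxy-5-methyl-5,6,7,8-tetrahydronaphthalene-2-carboxylic acid | C[C@@H](CO[Si](C)(C)C(C)(C)C)CCC[C@H](C)[C@@H]1CC[C@@H](C)c2c1cc(C(=O)O)c(OC)c2OC | intermediate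
24 | (5R,8S)-3,4-dihydroxy-8-[(2S,6R)-7-hydroxy-6-methylheptan-2-yl]-5-methyl-5,6,7,8-tetrahydronaphthalene-2-carboxylic acid | C[C@@H](CO)CCC[C@H](C)[C@@H]1CC[C@@H](C)c2c1cc(C(=O)O)c(O)c2O | target

Total step count: 14.
Longest linear sequence: 9 steps (5 → 6 → 8 → 10 → 11 → 18 → 20 → 21 → 23 → 24; steps 4, 5, 6, 7, 10, 11, 12, 13, 14).

Steps most likely to fail

1. Step 11 (proposed new method). The unstrained cyclohexene may re-close faster than ring B forms, so that the catalyst is spent on self-metathesis of 4 and decomposes before 18 is converted; closure from the C13 terminus to a seven-membered ring is a minor competing path. The fallback uses known chemistry: the ring is cut oxidatively and resewn by Wittig reactions. It sets out from 18. Exhaustive ozonolysis (O3, CH2Cl2/MeOH, −78 °C; Me2S) cleaves both alkenes and gives the keto-dialdehyde (3S,4S)-3-(2-acetyl-3,4-dimethoxyphenyl)-4-methylhexanedial F1. NaBH4 at low temperature reduces only the two aldehydes, the 2,6-disubstituted aryl ketone being hindered, to give the keto-diol F2. Iodine, PPh3 and imidazole give the diiodide F3, and PPh3 in hot MeCN the bis-phosphonium salt F4. Two equivalents of KN(SiMe3)2 give the bis-ylide F5. Its C2 ylide closes ring B by intramolecular Wittig olefination of the aryl methyl ketone through a six-membered transition ring (the C13 ylide would need a seven-membered one) to give the ylide F6. Aldehyde 3 then traps F6 as the Z isomer of 20, F7. Hydrogenation under the conditions of step 12 erases the alkene geometry and the fallback comes back to the route at 21.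

2. Step 12. Facial selectivity at C1 may be poor if the catalyst and the C4 substituent are mismatched, or the alkene flanked by the peri methoxy group may be reduced sluggishly. The fallback changes from catalyst-controlled syn addition to a stepwise radical reduction under product-stability control and sets out from 20. Hydrogen-atom-transfer hydrogenation (Mn(dpm)3 with dpm = 2,2,6,6-tetramethylheptane-3,5-dionate, PhSiH3, t-BuOOH, i-PrOH, rt) passes through the benzylic C1 radical. It should favour the trans isomer, in which both the C1 methyl and the C4 chain can be pseudoaxial and avoid the peri interactions with the C8 methoxy group and C5–H. The arene-conjugated alkene reacts first, giving the tetralin tert-butyl{[(2R,3E,6S)-6-[(1S,4R)-5,6-dimethoxy-4-methyl-1,2,3,4-tetrahydronaphthalen-1-yl]-2-methylhept-3-en-1-yl]oxy}dimethylsilane F8. Hydrogenation of its remaining C13=C14 bond (H2, palladium on carbon, EtOAc) comes back to the route at 21.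

3. Step 10. The ortho-substituted arylzinc may be lost by protonation or homocoupling before it transmetallates to the hindered nickel centre, and the alkyl radical may add to the isopropenyl group instead of being captured. The fallback avoids the organozinc altogether: metallaphotoredox decarboxylative arylation joins the free acid 10 and the aryl bromide 15 directly ([Ir{dF(CF3)ppy}2(dtbbpy)]PF6, NiCl2·glyme, 4,4'-di-tert-butyl-2,2'-bipyridine, Cs2CO3, DMF, blue light, rt). Here the carboxylate is oxidised to the same cyclohexenyl radical and the aryl–nickel species arises by oxidative addition of 15. It sets out from 10 and 15, comes back to the route at 18, and makes no new compound.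

Further compounds
F1 | step 11 | (3S,4S)-3-(2-acetyl-3,4-dimethoxyphenyl)-4-methylhexanedial | O=CC[C@H](C)[C@@H](c1ccc(OC)c(OC)c1C(C)=O)CC=O
F2 | step 11 | 1-{6-[(3S,4S)-1,6-dihydroxy-4-methylhexan-3-yl]-2,3-dimethoxyphenyl}ethan-1-one | OCC[C@H](C)[C@@H](c1ccc(OC)c(OC)c1C(C)=O)CCO
F3 | step 11 | 1-{6-[(3S,4S)-1,6-diiodo-4-methylhexan-3-yl]-2,3-dimethoxyphenyl}ethan-1-one | ICC[C@H](C)[C@@H](c1ccc(OC)c(OC)c1C(C)=O)CCI
F4 | step 11 | [(3S,4S)-3-(2-acetyl-3,4-dimethoxyphenyl)-4-methylhexane-1,6-diyl]bis(triphenylphosphonium) diiodide | c1ccccc1[P+](c1ccccc1)(c1ccccc1)CC[C@H](C)[C@@H](c1ccc(OC)c(OC)c1C(C)=O)CC[P+](c1ccccc1)(c1ccccc1)c1ccccc1.[I-].[I-]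
F5 | step 11 | 1-{6-[(3S,4S)-4-methyl-1,6-bis(triphenyl-λ5-phosphanylidene)hexan-3-yl]-2,3-dimethoxyphenyl}ethan-1-one | c1ccccc1P(c1ccccc1)(c1ccccc1)=CC[C@H](C)[C@@H](c1ccc(OC)c(OC)c1C(C)=O)CC=P(c1ccccc1)(c1ccccc1)c1ccccc1
F6 | step 11 | {(3S)-3-[(1S)-5,6-dimethoxy-4-methyl-1,2-dihydronaphthalen-1-yl]butylidene}triphenyl-λ5-phosphane | c1ccccc1P(c1ccccc1)(c1ccccc1)=CC[C@H](C)[C@@H]1CC=C(C)c2c1ccc(OC)c2OC
F7 | step 11 | tert-butyl{[(2R,3Z,6S)-6-[(1S)-5,6-dimethoxy-4-methyl-1,2-dihydronaphthalen-1-yl]-2-methylhept-3-en-1-yl]oxy}dimethylsilane | C[C@@H](CO[Si](C)(C)C(C)(C)C)/C=C\C[C@H](C)[C@@H]1CC=C(C)c2c1ccc(OC)c2OC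
F8 | step 12 | tert-butyl{[(2R,3E,6S)-6-[(1S,4R)-5,6-dimethoxy-4-methyl-1,2,3,4-tetrahydronaphthalen-1-yl]-2-methylhept-3-en-1-yl]oxy}dimethylsilane | C[C@@H](CO[Si](C)(C)C(C)(C)C)/C=C/C[C@H](C)[C@@H]1CC[C@@H](C)c2c1ccc(OC)c2OC
F0 | step 10 | none | none
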